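**Retrosynthetic overview** (macrolide numbering: C1 lactone carbonyl to C13 oxygen-bearing carbon, C14–C15 ethyl)
1. Enabling feature: the C5 hydroxyl oxygen and the C9 carbonyl carbon are 1,5-related through C6–C7–C8, so O5–C5–C6–C7–C8–C9 is a latent six-membered ring. The target is the open form of a 5,9-hemiketal; one oxidation level lower it is a 2,6-cis-2-alkenyl-tetrahydropyran bridged across the 14-membered lactone.
2. Last disconnections: C9–O5 (DDQ/H2O turns the ring C9–H into the C9 ketone and frees 5-OH), preceded by C3–OH to C3=O, so that the labile C2 centre is exposed only at the end.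
3. Key disconnection C8–C9: Prins macrocyclization of an open-chain hydroxy enal ester. O5 captures the C9 aldehyde as an oxocarbenium ion, the (E)-C7=C8 alkene attacks it, and the C7 bromide left behind is removed with Bu3SnH.
4. Seco ester: C1–O13 by Yamaguchi esterification of a C1–C8 acid (β-ketoimide tin aldol for C4–C5, Evans methylation for C6) with a C9–C15 hydroxy enal (Evans syn aldol, Wittig).
5. Ring order: no ring until step 16; there a transient 12-membered oxocarbenium ring, then tetrahydropyran and 14-membered lactone together through the C8–C9 bond; the tetrahydropyran is opened in step 20.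

Key step: step 16

Remark: C2 lies between the C1 and C3 carbonyl groups and can epimerize by enolization, so C3 is carried as a silyl ether, oxidized under neutral conditions in step 19, and (2R) is delivered under kinetic control.

**Step 1**
Reactants: 1 (E)-pent-3-enoic acid; 2 (S)-4-benzyloxazolidin-2-one
Product: 4 (S)-4-benzyl-3-[(E)-pent-3-enoyl]oxazolidin-2-one, via mixed pivalic anhydride 3 (not isolated)
Conditions: PivCl, Et3N, THF, −20 °C; then 2, LiCl, −20 °C to rt
Reagents that add atoms: none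
Why: N-acylation of the oxazolidinone through the mixed pivalic anhydride needs no strong base, so the β,γ-double bond should stay out of conjugation and keep its E geometry.

**Step 2**
Reactants: 4 (S)-4-benzyl-3-[(E)-pent-3-enoyl]oxazolidin-2-one
Product: 5 (S)-4-benzyl-3-[(2S,3E)-2-methylpent-3-enoyl]oxazolidin-2-one
Conditions: NaN(SiMe3)2, THF, −78 °C; then MeI, −78 °C
Reagents that add atoms: iodomethane, CI
Why: Evans asymmetric alkylation: the chelated sodium (Z)-dienolate should be methylated at the α-carbon on the face away from the benzyl group, which sets C6 as (S) and leaves the E-alkene in the β,γ-position.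

**Step 3**
Reactants: 5 (S)-4-benzyl-3-[(2S,3E)-2-methylpent-3-enoyl]oxazolidin-2-one
Product: 6 (2S,3E)-2-methylpent-3-en-1-ol
Conditions: LiBH4, MeOH (1 equiv), Et2O, 0 °C
Reagents that add atoms: none
Why: Reductive cleavage of the Evans auxiliary with LiBH4 should give the primary alcohol without touching the α-stereocentre or the alkene.

**Step 4**
Reactants: 6 (2S,3E)-2-methylpent-3-en-1-ol
Product: 7 (2S,3E)-2-methylpent-3-enal
Conditions: Dess–Martin periodinane, CH2Cl2, 0 °C; cold solution used directly in step 6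
Reagents that add atoms: none
Why: Dess–Martin oxidation is non-basic and fast at 0 °C, so the α-stereocentre should hold and the alkene should not move into conjugation before the aldehyde is consumed.

**Step 5**
Reactants: 8 4-benzyl-3-propanoyloxazolidin-2-one (the enantiomer that gives 10 and then 11); 9 propanoyl chloride
Product: 10 4-benzyl-3-[(2R)-2-methyl-3-oxopentanoyl]oxazolidin-2-one
Conditions: LiN(iPr)2, THF, −78 °C; then 9, −78 °C
Reagents that add atoms: none
Why: Evans C-acylation of the chelated lithium (Z)-enolate: the acid chloride should be attacked from the face opposite the benzyl group, which with the chosen enantiomer of 8 sets C2 as (R), and allylic strain in the product blocks enolization toward C2.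

**Step 6**
Reactants: 10 4-benzyl-3-[(2R)-2-methyl-3-oxopentanoyl]oxazolidin-2-one; 7 (2S,3E)-2-methylpent-3-enal
Product: 11 4-benzyl-3-[(2R,4S,5R,6S,7E)-5-hydroxy-2,4,6-trimethyl-3-oxonon-7-enoyl]oxazolidin-2-one
Conditions: Sn(OTf)2, Et3N, CH2Cl2, −20 °C; then 7, −78 °C
Reagents that add atoms: none
Why: Evans β-ketoimide aldol reaction through the divalent tin (Z)-enolate at C4: the closed transition state should give the 2,4-anti-4,5-syn adduct, so C4 (S) and C5 (R) are set by the C2 centre and the auxiliary, and this enolate control is expected to override the weak facial preference of the α-methyl aldehyde.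

**Step 7**
Reactants: 11 4-benzyl-3-[(2R,4S,5R,6S,7E)-5-hydroxy-2,4,6-trimethyl-3-oxonon-7-enoyl]oxazolidin-2-one
Product: 12 4-benzyl-3-[(2R,4S,5R,6S,7E)-2,4,6-trimethyl-3-oxo-5-(triethylsilyloxy)non-7-enoyl]oxazolidin-2-one
Conditions: Et3SiOTf, 2,6-lutidine, CH2Cl2, −78 °C
Reagents that add atoms: triethylsilyl trifluoromethanesulfonate, CC[Si](CC)(CC)OS(=O)(=O)C(F)(F)F
Why: Silylation of the C5 hydroxyl with a silyl triflate and a hindered base is fast at −78 °C and prevents retro-aldol cleavage and hydroxyl-directed reduction in the next step.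

**Step 8**
Reactants: 12 4-benzyl-3-[(2R,4S,5R,6S,7E)-2,4,6-trimethyl-3-oxo-5-(triethylsilyloxy)non-7-enoyl]oxazolidin-2-one
Product: 13 4-benzyl-3-[(2R,3S,4R,5R,6S,7E)-3-hydroxy-2,4,6-trimethyl-5-(triethylsilyloxy)non-7-enoyl]oxazolidin-2-one
Conditions: Zn(BH4)2, Et2O/CH2Cl2, −20 °C
Reagents that add atoms: none
Why: Chelation-controlled reduction of the β-ketoimide (zinc bridging the C3 ketone and the imide carbonyl, hydride anti to the C2 methyl) should give the 2,3-syn (3S) alcohol; this temporary centre only removes the acidity of C2–H and is oxidized back in step 19.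

**Step 9**
Reactants: 13 4-benzyl-3-[(2R,3S,4R,5R,6S,7E)-3-hydroxy-2,4,6-trimethyl-5-(triethylsilyloxy)non-7-enoyl]oxazolidin-2-one
Product: 14 4-benzyl-3-[(2R,3S,4S,5R,6S,7E)-3-(tert-butyldimethylsilyloxy)-2,4,6-trimethyl-5-(triethylsilyloxy)non-7-enoyl]oxazolidin-2-one
Conditions: tBuMe2SiOTf, 2,6-lutidine, CH2Cl2, 0 °C
Reagents that add atoms: tert-butyldimethylsilyl trifluoromethanesulfonate, CC(C)(C)[Si](C)(C)OS(=O)(=O)C(F)(F)F
Why: Silyl triflate protection of the hindered C3 alcohol as the robust TBS ether differentiates it from the more labile TES ether at C5.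

**Step 10**
Reactants: 14 4-benzyl-3-[(2R,3S,4S,5R,6S,7E)-3-(tert-butyldimethylsilyloxy)-2,4,6-trimethyl-5-(triethylsilyloxy)non-7-enoyl]oxazolidin-2-one
Product: 16 (2R,3S,4S,5R,6S,7E)-3-(tert-butyldimethylsilyloxy)-2,4,6-trimethyl-5-(triethylsilyloxy)non-7-enoic acid, via peroxy acid 15 (not isolated)
Conditions: LiOH, H2O2, THF/H2O (3:1), 0 °C; then aq. Na2SO3
Reagents that add atoms: hydrogen peroxide, OO
Why: Lithium hydroperoxide should attack the exocyclic imide carbonyl selectively (Evans auxiliary hydrolysis), the peroxy acid is reduced by sulfite, and the weakly basic medium should not epimerize C2 or disturb the silyl ethers.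

**Step 11**
Reactants: 17 (R)-4-benzyl-3-propanoyloxazolidin-2-one; 18 propanal
Product: 19 (R)-4-benzyl-3-[(2R,3S)-3-hydroxy-2-methylpentanoyl]oxazolidin-2-one
Conditions: Bu2BOTf, iPr2NEt, CH2Cl2, 0 °C; then 18, −78 to 0 °C; pH 7 buffer, MeOH, H2O2
Reagents that add atoms: none
Why: Evans syn aldol reaction: the (Z)-boron enolate should react through a Zimmerman–Traxler chair on the face opposite the benzyl group, which sets C12 and C13 (syn) in the sense needed for (12S,13S).

**Step 12**
Reactants: 19 (R)-4-benzyl-3-[(2R,3S)-3-hydroxy-2-methylpentanoyl]oxazolidin-2-one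
Product: 20 (2S,3S)-2-methylpentane-1,3-diol
Conditions: LiBH4, MeOH (1 equiv), THF, 0 °C
Reagents that add atoms: none
Why: Reductive cleavage of the auxiliary with LiBH4 should give the 1,3-diol without epimerization.

**Step 13**
Reactants: 20 (2S,3S)-2-methylpentane-1,3-diol
Product: 22 (2E,4S,5S)-5-hydroxy-4-methylhept-2-enal, via (2R,3S)-3-hydroxy-2-methylpentanal 21 (not isolated)
Conditions: PhI(OAc)2, 2,2,6,6-tetramethylpiperidin-1-oxyl (TEMPO, 10 mol %), CH2Cl2, rt; then Ph3P=CHCHO, toluene, 60 °C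
Reagents that add atoms: (triphenylphosphoranylidene)acetaldehyde, O=CC=P(c1ccccc1)(c1ccccc1)c1ccccc1
Why: The nitroxyl-catalysed oxidation should take the primary alcohol selectively, and the stabilized formyl ylide converts the aldehyde in the same pot into the (E)-enal (Wittig reaction) before the β-hydroxy aldehyde can epimerize or eliminate.

**Step 14**
Reactants: 16 (2R,3S,4S,5R,6S,7E)-3-(tert-butyldimethylsilyloxy)-2,4,6-trimethyl-5-(triethylsilyloxy)non-7-enoic acid; 22 (2E,4S,5S)-5-hydroxy-4-methylhept-2-enal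
Product: 24 (3S,4S,5E)-4-methyl-7-oxohept-5-en-3-yl (2R,3S,4S,5R,6S,7E)-3-(tert-butyldimethylsilyloxy)-2,4,6-trimethyl-5-(triethylsilyloxy)non-7-enoate, via Yamaguchi mixed anhydride 23 (not isolated)
Conditions: 2,4,6-trichlorobenzoyl chloride, Et3N, THF, rt; then 22, 4-(dimethylamino)pyridine, toluene, rt
Reagents that add atoms: none
Why: Yamaguchi esterification should join the hindered secondary C13 alcohol to the C1 acid through the mixed anhydride, and the enal is not touched under these conditions.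

**Step 15**
Reactants: 24 (3S,4S,5E)-4-methyl-7-oxohept-5-en-3-yl (2R,3S,4S,5R,6S,7E)-3-(tert-butyldimethylsilyloxy)-2,4,6-trimethyl-5-(triethylsilyloxy)non-7-enoate
Product: 25 (3S,4S,5E)-4-methyl-7-oxohept-5-en-3-yl (2R,3S,4S,5R,6S,7E)-3-(tert-butyldimethylsilyloxy)-5-hydroxy-2,4,6-trimethylnon-7-enoate
Conditions: HF·pyridine, pyridine, THF, 0 °C
Reagents that add atoms: none
Why: Buffered HF·pyridine should cleave the secondary triethylsilyl ether at C5 much faster than the tert-butyldimethylsilyl ether at C3, and the near-neutral medium should keep the freed C5 hydroxyl from lactonizing onto C1.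

**Step 16**
Reactants: 25 (3S,4S,5E)-4-methyl-7-oxohept-5-en-3-yl (2R,3S,4S,5R,6S,7E)-3-(tert-butyldimethylsilyloxy)-5-hydroxy-2,4,6-trimethylnon-7-enoate
Product: 27 (2R,3S,4S,5S,6R,7S,8R,9R,10E,12S,13S)-7-bromo-3-(tert-butyldimethylsilyloxy)-5,9-epoxy-2,4,6,8,12-pentamethylpentadec-10-en-13-olide, via macrocyclic oxocarbenium bromide 26 (not isolated)
Conditions: Me3SiBr (1.5 equiv), In(OTf)3 (10 mol %), CH2Cl2 (0.002 M), −78 to 0 °C
Reagents that add atoms: bromotrimethylsilane, C[Si](C)(C)Br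
Why: Me3SiBr and the indium triflate should condense the C5 hydroxyl with the C9 aldehyde to the 12-membered (E)-oxocarbenium ion 26, the (E)-C7=C8 alkene then attacks C9 through a chair transition state and bromide captures the resulting C7 cation (Prins cyclization). The closest known reaction type is the Prins macrocyclization of ester-tethered hydroxy alkenyl aldehydes, which gives 2,6-cis-tetrahydropyrans bridged across 14-membered lactones, combined with the silyl bromide variant that delivers 4-bromotetrahydropyrans. The tetrahydropyran (O5, C5, C6, C7, C8, C9) closes by 6-endo attack of the alkene on the oxocarbenium carbon, and the same C8–C9 bond closes the 14-membered lactone ring as a transannular stitch across the 12-membered oxocarbenium ring. C9 is set cis to C5 by the E-oxocarbenium geometry (both ring substituents equatorial), C8 is set as in the target by the E geometry of the alkene, which places its methyl group equatorial, and C7 by equatorial bromide capture (this centre is removed in step 17). The step needs the chair with the C4 chain at C5 equatorial and the C6 methyl axial to win over the ring-flipped chair, which would give the C8 epimer; the larger penalty for an axial substituent next to the ring oxygen should secure this, while high dilution and fast bromide capture are counted on to suppress oligomerization and 2-oxonia-Cope scrambling.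

**Step 17**
Reactants: 27 (2R,3S,4S,5S,6R,7S,8R,9R,10E,12S,13S)-7-bromo-3-(tert-butyldimethylsilyloxy)-5,9-epoxy-2,4,6,8,12-pentamethylpentadec-10-en-13-olide
Product: 28 (2R,3S,4S,5R,6S,8S,9S,10E,12S,13S)-3-(tert-butyldimethylsilyloxy)-5,9-epoxy-2,4,6,8,12-pentamethylpentadec-10-en-13-olide
Conditions: Bu3SnH, 2,2'-azobis(2-methylpropionitrile) (10 mol %), toluene, 80 °C
Reagents that add atoms: none
Why: Radical chain dehalogenation with the tin hydride should replace the C7 bromine by hydrogen; the C7 radical has no alkene within reach for a favourable cyclization and no retained stereocentre is affected.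

**Step 18**
Reactants: 28 (2R,3S,4S,5R,6S,8S,9S,10E,12S,13S)-3-(tert-butyldimethylsilyloxy)-5,9-epoxy-2,4,6,8,12-pentamethylpentadec-10-en-13-olide
Product: 29 (2R,3S,4R,5R,6S,8S,9S,10E,12S,13S)-5,9-epoxy-3-hydroxy-2,4,6,8,12-pentamethylpentadec-10-en-13-olide
Conditions: HF·pyridine, THF, 0 °C to rt
Reagents that add atoms: none
Why: Fluoride-mediated cleavage of the C3 silyl ether should free the only hydroxyl of the molecule, because the C5 oxygen is still tied up in the tetrahydropyran.

**Step 19**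
Reactants: 29 (2R,3S,4R,5R,6S,8S,9S,10E,12S,13S)-5,9-epoxy-3-hydroxy-2,4,6,8,12-pentamethylpentadec-10-en-13-olide
Product: 30 (2R,4S,5R,6S,8S,9S,10E,12S,13S)-5,9-epoxy-2,4,6,8,12-pentamethyl-3-oxopentadec-10-en-13-olide
Conditions: Dess–Martin periodinane, CH2Cl2, 0 °C to rt
Reagents that add atoms: none
Why: Dess–Martin oxidation should turn the C3 alcohol into the ketone under neutral conditions that do not involve the C2–H bond, so the (2R) centre set in step 5 enters the β-keto lactone intact.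

**Step 20**
Reactants: 30 (2R,4S,5R,6S,8S,9S,10E,12S,13S)-5,9-epoxy-2,4,6,8,12-pentamethyl-3-oxopentadec-10-en-13-olide
Product: 32 (2R,4S,5R,6S,8S,10E,12S,13S)-5-hydroxy-2,4,6,8,12-pentamethyl-3,9-dioxopentadec-10-en-13-olide (target), via 5,9-hemiketal 31 (not isolated)
Conditions: 2,3-dichloro-5,6-dicyano-1,4-benzoquinone (DDQ, 2 equiv), ClCH2CH2Cl/H2O (10:1), rt to 45 °C
Reagents that add atoms: water, O
Why: DDQ should abstract the axial C9 hydride (allylic and α to the ring oxygen) to give a conjugated oxocarbenium ion, water adds to give hemiketal 31, and its ring-chain tautomer is the 5-hydroxy 9-keto (E)-enone (oxidative cleavage of an allylic ether by DDQ); only the temporary C9 centre is lost.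

**Compound list**
1 | (E)-pent-3-enoic acid | C/C=C/CC(=O)O | starting material
2 | (S)-4-benzyloxazolidin-2-one | O=C1N[C@@H](Cc2ccccc2)CO1 | starting material
3 | (E)-pent-3-enoic pivalic anhydride | C/C=C/CC(=O)OC(=O)C(C)(C)C | intermediate
4 | (S)-4-benzyl-3-[(E)-pent-3-enoyl]oxazolidin-2-one | C/C=C/CC(=O)N1[C@@H](Cc2ccccc2)COC1=O | intermediate
5 | (S)-4-benzyl-3-[(2S,3E)-2-methylpent-3-enoyl]oxazolidin-2-one | O=C(N1[C@@H](Cc2ccccc2)COC1=O)[C@@H](C)/C=C/C | intermediate
6 | (2S,3E)-2-methylpent-3-en-1-ol | OC[C@@H](C)/C=C/C | intermediate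
7 | (2S,3E)-2-methylpent-3-enal | O=C[C@@H](C)/C=C/C | intermediate
8 | 4-benzyl-3-propanoyloxazolidin-2-one (one enantiomer; auxiliary stereocentre left unspecified in the SMILES of 8, 10–14 and F1–F3) | CCC(=O)N1C(Cc2ccccc2)COC1=O | starting material
9 | propanoyl chloride | CCC(=O)Cl | starting material
10 | 4-benzyl-3-[(2R)-2-methyl-3-oxopentanoyl]oxazolidin-2-one | O=C(N1C(Cc2ccccc2)COC1=O)[C@H](C)C(=O)CC | intermediate
11 | 4-benzyl-3-[(2R,4S,5R,6S,7E)-5-hydroxy-2,4,6-trimethyl-3-oxonon-7-enoyl]oxazolidin-2-one | O=C(N1C(Cc2ccccc2)COC1=O)[C@H](C)C(=O)[C@@H](C)[C@H](O)[C@@H](C)/C=C/C | intermediate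
12 | 4-benzyl-3-[(2R,4S,5R,6S,7E)-2,4,6-trimethyl-3-oxo-5-(triethylsilyloxy)non-7-enoyl]oxazolidin-2-one | O=C(N1C(Cc2ccccc2)COC1=O)[C@H](C)C(=O)[C@@H](C)[C@H](O[Si](CC)(CC)CC)[C@@H](C)/C=C/C | intermediate
13 | 4-benzyl-3-[(2R,3S,4R,5R,6S,7E)-3-hydroxy-2,4,6-trimethyl-5-(triethylsilyloxy)non-7-enoyl]oxazolidin-2-one | O=C(N1C(Cc2ccccc2)COC1=O)[C@H](C)[C@@H](O)[C@@H](C)[C@H](O[Si](CC)(CC)CC)[C@@H](C)/C=C/C | intermediate
14 | 4-benzyl-3-[(2R,3S,4S,5R,6S,7E)-3-(tert-butyldimethylsilyloxy)-2,4,6-trimethyl-5-(triethylsilyloxy)non-7-enoyl]oxazolidin-2-one | O=C(N1C(Cc2ccccc2)COC1=O)[C@H](C)[C@@H](O[Si](C)(C)C(C)(C)C)[C@@H](C)[C@H](O[Si](CC)(CC)CC)[C@@H](C)/C=C/C | intermediate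
15 | (2R,3S,4S,5R,6S,7E)-3-(tert-butyldimethylsilyloxy)-2,4,6-trimethyl-5-(triethylsilyloxy)non-7-eneperoxoic acid | OOC(=O)[C@H](C)[C@@H](O[Si](C)(C)C(C)(C)C)[C@@H](C)[C@H](O[Si](CC)(CC)CC)[C@@H](C)/C=C/C | intermediate
16 | (2R,3S,4S,5R,6S,7E)-3-(tert-butyldimethylsilyloxy)-2,4,6-trimethyl-5-(triethylsilyloxy)non-7-enoic acid | OC(=O)[C@H](C)[C@@H](O[Si](C)(C)C(C)(C)C)[C@@H](C)[C@H](O[Si](CC)(CC)CC)[C@@H](C)/C=C/C | intermediate
17 | (R)-4-benzyl-3-propanoyloxazolidin-2-one | CCC(=O)N1[C@H](Cc2ccccc2)COC1=O | starting material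
18 | propanal | CCC=O | starting material
19 | (R)-4-benzyl-3-[(2R,3S)-3-hydroxy-2-methylpentanoyl]oxazolidin-2-one | CC[C@H](O)[C@@H](C)C(=O)N1[C@H](Cc2ccccc2)COC1=O | intermediate
20 | (2S,3S)-2-methylpentane-1,3-diol | CC[C@H](O)[C@@H](C)CO | intermediate
21 | (2R,3S)-3-hydroxy-2-methylpentanal | CC[C@H](O)[C@@H](C)C=O | intermediate
22 | (2E,4S,5S)-5-hydroxy-4-methylhept-2-enal | CC[C@H](O)[C@@H](C)/C=C/C=O | intermediate
23 | mixed anhydride of acid 16 with 2,4,6-trichlorobenzoic acid | O=C(OC(=O)c1c(Cl)cc(Cl)cc1Cl)[C@H](C)[C@@H](O[Si](C)(C)C(C)(C)C)[C@@H](C)[C@H](O[Si](CC)(CC)CC)[C@@H](C)/C=C/C | intermediate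
24 | (3S,4S,5E)-4-methyl-7-oxohept-5-en-3-yl (2R,3S,4S,5R,6S,7E)-3-(tert-butyldimethylsilyloxy)-2,4,6-trimethyl-5-(triethylsilyloxy)non-7-enoate | CC[C@H](OC(=O)[C@H](C)[C@@H](O[Si](C)(C)C(C)(C)C)[C@@H](C)[C@H](O[Si](CC)(CC)CC)[C@@H](C)/C=C/C)[C@@H](C)/C=C/C=O | intermediate
25 | (3S,4S,5E)-4-methyl-7-oxohept-5-en-3-yl (2R,3S,4S,5R,6S,7E)-3-(tert-butyldimethylsilyloxy)-5-hydroxy-2,4,6-trimethylnon-7-enoate | CC[C@H](OC(=O)[C@H](C)[C@@H](O[Si](C)(C)C(C)(C)C)[C@@H](C)[C@H](O)[C@@H](C)/C=C/C)[C@@H](C)/C=C/C=O | intermediate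
26 | 12-membered (E)-oxocarbenium bromide formed from O5 and C9 of 25 (ring O5, C9–C13, lactone O, C1–C5; (E)-pent-3-en-2-yl side chain on C5) | CC[C@@H]1OC(=O)[C@H](C)[C@@H](O[Si](C)(C)C(C)(C)C)[C@@H](C)[C@@H]([C@@H](C)/C=C/C)/[O+]=C/C=C/[C@@H]1C.[Br-] | intermediate
27 | (2R,3S,4S,5S,6R,7S,8R,9R,10E,12S,13S)-7-bromo-3-(tert-butyldimethylsilyloxy)-5,9-epoxy-2,4,6,8,12-pentamethylpentadec-10-en-13-olide | CC[C@@H]1OC(=O)[C@H](C)[C@@H](O[Si](C)(C)C(C)(C)C)[C@@H](C)[C@H]2[C@@H](C)[C@@H](Br)[C@H](C)[C@H](O2)/C=C/[C@@H]1C | intermediate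
28 | (2R,3S,4S,5R,6S,8S,9S,10E,12S,13S)-3-(tert-butyldimethylsilyloxy)-5,9-epoxy-2,4,6,8,12-pentamethylpentadec-10-en-13-olide | CC[C@@H]1OC(=O)[C@H](C)[C@@H](O[Si](C)(C)C(C)(C)C)[C@@H](C)[C@H]2[C@@H](C)C[C@H](C)[C@H](O2)/C=C/[C@@H]1C | intermediate
29 | (2R,3S,4R,5R,6S,8S,9S,10E,12S,13S)-5,9-epoxy-3-hydroxy-2,4,6,8,12-pentamethylpentadec-10-en-13-olide | CC[C@@H]1OC(=O)[C@H](C)[C@@H](O)[C@@H](C)[C@H]2[C@@H](C)C[C@H](C)[C@H](O2)/C=C/[C@@H]1C | intermediate
30 | (2R,4S,5R,6S,8S,9S,10E,12S,13S)-5,9-epoxy-2,4,6,8,12-pentamethyl-3-oxopentadec-10-en-13-olide | CC[C@@H]1OC(=O)[C@H](C)C(=O)[C@@H](C)[C@H]2[C@@H](C)C[C@H](C)[C@H](O2)/C=C/[C@@H]1C | intermediate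
31 | (2R,4S,5R,6S,8S,9S,10E,12S,13S)-5,9-epoxy-9-hydroxy-2,4,6,8,12-pentamethyl-3-oxopentadec-10-en-13-olide (5,9-hemiketal, hydroxyl axial) | CC[C@@H]1OC(=O)[C@H](C)C(=O)[C@@H](C)[C@H]2[C@@H](C)C[C@H](C)[C@](O)(O2)/C=C/[C@@H]1C | intermediate
32 | (2R,4S,5R,6S,8S,10E,12S,13S)-5-hydroxy-2,4,6,8,12-pentamethyl-3,9-dioxopentadec-10-en-13-olide, equal to (3R,5S,6R,7S,9S,11E,13S,14S)-14-ethyl-6-hydroxy-3,5,7,9,13-pentamethyl-1-oxacyclotetradec-11-ene-2,4,10-trione | CC[C@@H]1OC(=O)[C@H](C)C(=O)[C@@H](C)[C@H](O)[C@@H](C)C[C@H](C)C(=O)/C=C/[C@@H]1C | target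

**Totals:** 20 steps. Longest linear sequence: 16 steps (steps 1–4, 6–10, 14–20).

**Steps most likely to fail**

Step 16. What may go wrong: intermolecular acetal formation and oligomerization may outrun ring closure; closure through the ring-flipped chair would erode facial selectivity at C8; 2-oxonia-Cope rearrangement may scramble the alkene; the C5 hydroxyl may lactonize onto C1 under Lewis acid. The fallback forms the C8–C9 bond between the two fragments first and closes the large ring by lactonization. It sets out from 14 and 22 and comes back at 28. Selective cleavage of the triethylsilyl ether of 14 (HF·pyridine, pyridine, THF) should give the hydroxy imide F1. Intermolecular Prins cyclization of F1 with 22 (Me3SiBr, In(OTf)3, CH2Cl2, −78 to 0 °C) should give the bromotetrahydropyran imide F2. Tin hydride reduction (Bu3SnH, radical initiator, toluene, 80 °C) should give the debrominated tetrahydropyran imide F3. LiOH/H2O2 should remove the auxiliary to give the seco acid F4. Yamaguchi macrolactonization of F4 (2,4,6-trichlorobenzoyl chloride, Et3N, then 4-(dimethylamino)pyridine, toluene, high dilution) closes the 14-membered ring and returns to 28.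

Step 20. What may go wrong: hydride abstraction from the cyclic allylic ether may be sluggish, so oxidation at the enolizable C2 position or at the allylic C12–H competes; the hemiketal may also be slow to open. The fallback replaces hydride abstraction by radical C–H bromination and moves this event ahead of the C3 adjustment. It sets out from 28 and comes back at 32. N-Bromosuccinimide with a radical initiator in PhCF3 (solid NaHCO3, 80 °C) should brominate the doubly activated C9–H to the α-bromo ether F5 (not isolated). Methanol with NaHCO3 should convert it into the methyl ketal F6. Bu4NF buffered with AcOH should give the ketal alcohol F7. Dess–Martin periodinane should give the ketal ketone F8. Pyridinium p-toluenesulfonate in acetone/H2O should hydrolyse the ketal through hemiketal 31 to 32.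

Step 6. What may go wrong: facial selectivity may erode in this double stereodifferentiating addition, where the enolate must override the aldehyde; the β,γ-double bond of the aldehyde may also migrate into conjugation. The fallback builds C4–C5 and C2–C3 by two successive Evans boron aldol reactions, which are known to dominate over aldehyde bias. It sets out from 7, F15 and 17 and comes back at 16. Bu2BOTf/iPr2NEt aldol reaction of F15 with 7 should give the syn aldol imide F9. Et3SiOTf/2,6-lutidine should give the silyl ether F10. LiBH4 should give the primary alcohol F11. Dess–Martin periodinane should give the aldehyde F12. Bu2BOTf/iPr2NEt aldol reaction of 17 with F12 should give the second syn aldol imide F13. tBuMe2SiOTf/2,6-lutidine should give the bis-silyl imide F14. LiOH/H2O2 then returns to 16.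

**Further compounds**
F1 | step 16 | 4-benzyl-3-[(2R,3S,4S,5R,6S,7E)-3-(tert-butyldimethylsilyloxy)-5-hydroxy-2,4,6-trimethylnon-7-enoyl]oxazolidin-2-one | O=C(N1C(Cc2ccccc2)COC1=O)[C@H](C)[C@@H](O[Si](C)(C)C(C)(C)C)[C@@H](C)[C@H](O)[C@@H](C)/C=C/C
F2 | step 16 | bromotetrahydropyran imide: 2,6-cis-tetrahydropyran (O5, C5–C9) with equatorial Br at C7, the (E)-C10–C15 chain with free C13 hydroxyl on C9 and the silylated C1–C4 imide chain on C5 | O=C(N1C(Cc2ccccc2)COC1=O)[C@H](C)[C@@H](O[Si](C)(C)C(C)(C)C)[C@@H](C)[C@H]2[C@@H](C)[C@@H](Br)[C@H](C)[C@H](O2)/C=C/[C@H](C)[C@@H](O)CC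
F3 | step 16 | debrominated tetrahydropyran imide (F2 with H in place of Br at C7) | O=C(N1C(Cc2ccccc2)COC1=O)[C@H](C)[C@@H](O[Si](C)(C)C(C)(C)C)[C@@H](C)[C@H]2[C@@H](C)C[C@H](C)[C@H](O2)/C=C/[C@H](C)[C@@H](O)CC
F4 | step 16 | seco acid: C1 carboxylic acid of F3 after removal of the oxazolidinone, C13 hydroxyl free | OC(=O)[C@H](C)[C@@H](O[Si](C)(C)C(C)(C)C)[C@@H](C)[C@H]2[C@@H](C)C[C@H](C)[C@H](O2)/C=C/[C@H](C)[C@@H](O)CC
F5 | step 20 | (9R)-9-bromo derivative of 28 (α-bromo ether, bromine axial) | CC[C@@H]1OC(=O)[C@H](C)[C@@H](O[Si](C)(C)C(C)(C)C)[C@@H](C)[C@H]2[C@@H](C)C[C@H](C)[C@](Br)(O2)/C=C/[C@@H]1C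
F6 | step 20 | (9S)-9-methoxy derivative of 28 (methyl ketal, methoxy axial) | CC[C@@H]1OC(=O)[C@H](C)[C@@H](O[Si](C)(C)C(C)(C)C)[C@@H](C)[C@H]2[C@@H](C)C[C@H](C)[C@](OC)(O2)/C=C/[C@@H]1C
F7 | step 20 | (9S)-9-methoxy derivative of 29 (ketal alcohol, C3 hydroxyl free) | CC[C@@H]1OC(=O)[C@H](C)[C@@H](O)[C@@H](C)[C@H]2[C@@H](C)C[C@H](C)[C@](OC)(O2)/C=C/[C@@H]1C
F8 | step 20 | (9S)-9-methoxy derivative of 30 (ketal ketone, methyl ketal of hemiketal 31) | CC[C@@H]1OC(=O)[C@H](C)C(=O)[C@@H](C)[C@H]2[C@@H](C)C[C@H](C)[C@](OC)(O2)/C=C/[C@@H]1C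
F9 | step 6 | (S)-4-benzyl-3-[(2S,3R,4S,5E)-3-hydroxy-2,4-dimethylhept-5-enoyl]oxazolidin-2-one | O=C(N1[C@@H](Cc2ccccc2)COC1=O)[C@@H](C)[C@H](O)[C@@H](C)/C=C/C
F10 | step 6 | (S)-4-benzyl-3-[(2S,3R,4S,5E)-2,4-dimethyl-3-(triethylsilyloxy)hept-5-enoyl]oxazolidin-2-one | O=C(N1[C@@H](Cc2ccccc2)COC1=O)[C@@H](C)[C@H](O[Si](CC)(CC)CC)[C@@H](C)/C=C/C
F11 | step 6 | (2R,3R,4S,5E)-2,4-dimethyl-3-(triethylsilyloxy)hept-5-en-1-ol | OC[C@@H](C)[C@H](O[Si](CC)(CC)CC)[C@@H](C)/C=C/C
F12 | step 6 | (2S,3R,4S,5E)-2,4-dimethyl-3-(triethylsilyloxy)hept-5-enal | O=C[C@@H](C)[C@H](O[Si](CC)(CC)CC)[C@@H](C)/C=C/C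
F13 | step 6 | (R)-4-benzyl-3-[(2R,3S,4R,5R,6S,7E)-3-hydroxy-2,4,6-trimethyl-5-(triethylsilyloxy)non-7-enoyl]oxazolidin-2-one | O=C(N1[C@H](Cc2ccccc2)COC1=O)[C@H](C)[C@@H](O)[C@@H](C)[C@H](O[Si](CC)(CC)CC)[C@@H](C)/C=C/C
F14 | step 6 | (R)-4-benzyl-3-[(2R,3S,4S,5R,6S,7E)-3-(tert-butyldimethylsilyloxy)-2,4,6-trimethyl-5-(triethylsilyloxy)non-7-enoyl]oxazolidin-2-one | O=C(N1[C@H](Cc2ccccc2)COC1=O)[C@H](C)[C@@H](O[Si](C)(C)C(C)(C)C)[C@@H](C)[C@H](O[Si](CC)(CC)CC)[C@@H](C)/C=C/C
F15 | step 6 | (S)-4-benzyl-3-propanoyloxazolidin-2-one (starting material) | CCC(=O)N1[C@@H](Cc2ccccc2)COC1=O
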